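The constants used here were set for the occasion; the rest is arithmetic.

The charge holds J and Q in the ratio 46.0 to one, but the rates hang on more than that ratio, so I begin by turning each step into a clock.

    L + J ⇌ J + Z (K1 = 4.6, k1 = 3.62 M⁻¹ min⁻¹, Ea1 = 62.0 kJ mol⁻¹, ΔH1 = −71.0 kJ mol⁻¹)
    E + Q + Z ⇌ Q + G (K2 = 150 M⁻¹, k2 = 223 M⁻² min⁻¹, Ea2 = 43.0 kJ mol⁻¹, ΔH2 = −8.00 kJ mol⁻¹)
    (constants at 70 °C)

| flask | L | E | J | Q | temperature | time |
|---|---|---|---|---|---|---|
| violet | 0.28 M | 0.900 equiv | 4.6 mol% | 0.1 mol% | −5 °C | 5.0 h |
| amber | 0.28 M | 0.900 equiv | 4.6 mol% | 0.1 mol% | 45 °C | 5.0 h |
| red | 0.28 M | 0.900 equiv | 4.6 mol% | 0.1 mol% | 70 °C | 5.0 h |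
| green | 0.28 M | 0.900 equiv | 4.6 mol% | 0.1 mol% | 20 °C | 5.0 h |

- all constants are for 70 °C and move with temperature by the activation energies and enthalpies

- which flask leads in amount of G, in percent of the L charged ("all alike" within 1.5 percentage points) (violet / amber / red / green / all alike)
- how much G is there at the end, in percent of the L charged: violet
- how much G is there at the end, in percent of the L charged: amber
- how much G is there at the end, in percent of the L charged: red
- how much G is there at the end, in percent of the L charged: green

J is not consumed in the first step, so the forward arrow takes L at a first-order rate a, the first rate constant times J, which is 0.0466 min⁻¹ in red. But the second step has Q and E on its left. While E stands near its charge, the forward arrow takes Z at a pseudo-first-order rate b, the second rate constant times Q times E, which is 0.0157 min⁻¹ in red.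

From violet to red, a grows by a factor 440 and b by 68, so a over b is 2.97 in red but 0.459 in violet. Violet therefore has a = 0.00641 h⁻¹ and b = 0.0139 h⁻¹.

Two first-order steps in series invite one number. I take the time multiplied by the square root of a times b and call it the passage number x; I compute it for violet as 0.0473. With x small, E near its charge and the returns set aside, I reckon the fraction of L that has reached G as one minus (one plus x) times exp(−x), which for violet is 0.108%.

But red has x = 8.13, larger than in violet. That is far outside the rule, so I commit there to no figure beyond a lead for red, with E, the limiting reagent, charged at 0.900 of L.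

The forecast names red and gives violet 0.11%, amber 43.5%, red 70.5% and green 4.8%, on the ground that “the cold flasks barely get through the two-step sequence”.

The simulation puts red in the lead, with violet 0.108%, amber 43.5%, red 71.6% and green 4.79%.

In violet, the half-lives by the forward rate of each step alone at the asked time, 110 h for L and 50 h for Z, are both longer than the 5.0 h run, as is the relaxation half-life of the second step, both ways together, 47.6 h, and the passage number of 0.0473 stands beside a G of 0.108%. Green, with E at 94.7% of its charge, has a = 0.0687 h⁻¹, b = 0.0722 h⁻¹ and x = 0.352, which gives 4.92% against the 4.79% of G in the flask.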